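**Retrosynthetic overview**
1. Target 22 ⇐ diol 19 ⇐ bis-silyl ether 18: O13 acetate and O3 tiglate are put on last.
2. 18 ⇐ open-chain ynal 17: one nickel-catalysed carbonylative [2+2+1] closure of aldehyde C6, alkyne C7≡C11 and CO. The butenolide and the ten-membered carbocycle form together, last, and C6 is set here.
3. 17 ⇐ alkenyl iodide 12 + β-silyloxy boronic ester 6. Key disconnection: C1–C2 by a stereospecific 1,2-shift of C2 from boron to carbon (Zweifel olefination), which turns an (E)-alkenyl metal into the (Z)-C1=C10 alkene.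
4. 6 ⇐ enal 4 (propanal + glyoxal monoacetal) by enantioselective borylmethyl addition (sets C3). 12 ⇐ hexa-1,5-diyne by hydroxymethylation and methylalumination–iodination.

Assumption: germacrane numbering is used (ring C1–C10, lactone C12(=O)–O–C6 with C7=C11, C13 = CH2 on C11, C14 = methyl on C10, C15 = methyl on C4); read from the SMILES the target is (3S,6R), 1(10)Z, 4E, with an (E)-2-methylbut-2-enoate (tiglate) at O3.

**Step 1**
Reactants: 1 propanal; 2 2,2-dimethoxyacetaldehyde
Product: 4 (E)-4,4-dimethoxy-2-methylbut-2-enal, via aldol adduct 3 (not isolated)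
Conditions: pyrrolidine (10 mol %), propanoic acid (10 mol %), H2O/toluene, 40 °C, slow addition of 1
Reagents that add atoms: none
Why: Amine-catalysed crossed aldol condensation in which the enamine of propanal adds to the non-enolisable acetal aldehyde and the adduct dehydrates to the thermodynamically favoured (E)-enal, fixing the C4=C5 geometry.

**Step 2**
Reactants: 4 (E)-4,4-dimethoxy-2-methylbut-2-enal
Product: 5 (2S,3E)-5,5-dimethoxy-3-methyl-1-(4,4,5,5-tetramethyl-1,3,2-dioxaborolan-2-yl)pent-3-en-2-ol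
Conditions: CH2(Bpin)2 (1.3 equiv), Cu(NCMe)4PF6 (5 mol %), chiral BINOL-derived phosphoramidite (10 mol %), LiOtBu (1.3 equiv), THF, 22 °C; aq. NH4Cl
Reagents that add atoms: bis[(pinacolato)boryl]methane, CC1(C)OB(CB2OC(C)(C)C(C)(C)O2)OC1(C)C
Why: Copper-catalysed enantioselective 1,2-addition of a borylmethyl-copper nucleophile (formed from the geminal diboron reagent by alkoxide-induced deborylation) to the aldehyde, in which the chiral phosphoramidite–copper complex selects the aldehyde face and sets C3 as S while leaving the C2 boron handle in place.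

**Step 3**
Reactants: 5 (2S,3E)-5,5-dimethoxy-3-methyl-1-(4,4,5,5-tetramethyl-1,3,2-dioxaborolan-2-yl)pent-3-en-2-ol
Product: 6 tert-butyl{[(2S,3E)-5,5-dimethoxy-3-methyl-1-(4,4,5,5-tetramethyl-1,3,2-dioxaborolan-2-yl)pent-3-en-2-yl]oxy}dimethylsilane
Conditions: TBSCl, imidazole, DMF, rt
Reagents that add atoms: tert-butyldimethylsilyl chloride, CC(C)(C)[Si](C)(C)Cl
Why: Standard silyl ether formation under non-acidic conditions that spare the acetal, masking the alcohol so that the later boronate complex carries no free β-oxide.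

**Step 4**
Reactants: 7 hexa-1,5-diyne
Product: 10 tert-butyl(hepta-2,6-diyn-1-yloxy)dimethylsilane, via lithium hexa-1,5-diyn-1-ide 8 (not isolated), via lithium hepta-2,6-diyn-1-olate 9 (not isolated)
Conditions: n-BuLi (1 equiv; 7 in threefold excess), THF, −78 °C; (CH2O)n, −78 °C to rt; TBSCl, DMF, rt
Reagents that add atoms: formaldehyde (from paraformaldehyde), C=O; tert-butyldimethylsilyl chloride, CC(C)(C)[Si](C)(C)Cl
Why: Monolithiation of the symmetric diyne (used in excess to suppress double reaction), acetylide addition to formaldehyde and in situ silylation of the lithium alkoxide give the propargylic silyl ether carrying C13 in one flask.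

**Step 5**
Reactants: 10 tert-butyl(hepta-2,6-diyn-1-yloxy)dimethylsilane
Product: 12 (E)-tert-butyl[(7-iodo-6-methylhept-6-en-2-yn-1-yl)oxy]dimethylsilane, via (E)-alkenyl dimethylalane 11 (not isolated)
Conditions: AlMe3 (2 equiv), Cp2ZrCl2 (20 mol %), CH2Cl2, −20 °C to rt; I2, THF, −30 °C
Reagents that add atoms: trimethylaluminium, C[Al](C)C; iodine, II
Why: Zirconium-catalysed Negishi carboalumination adds methyl and aluminium syn across the terminal alkyne only (methyl to the internal carbon C10), and iodinolysis with retention gives the (E)-iodide with iodine cis to the new methyl group.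

**Step 6**
Reactants: 12 (E)-tert-butyl[(7-iodo-6-methylhept-6-en-2-yn-1-yl)oxy]dimethylsilane; 6 tert-butyl{[(2S,3E)-5,5-dimethoxy-3-methyl-1-(4,4,5,5-tetramethyl-1,3,2-dioxaborolan-2-yl)pent-3-en-2-yl]oxy}dimethylsilane
Product: 16 (4S,2E,6Z)-4,12-bis(tert-butyldimethylsilyloxy)-1,1-dimethoxy-3,7-dimethyldodeca-2,6-dien-10-yne, via alkenyllithium 13 (not isolated), via lithium boronate complex 14 (not isolated), via β-iodo boronic ester 15 (not isolated)
Conditions: 12, t-BuLi (2 equiv), Et2O, −78 °C; 6, THF, −78 °C; I2, MeOH, −78 °C; NaOMe, MeOH, −78 °C to rt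
Reagents that add atoms: none
Why: Zweifel olefination, in which iodine–lithium exchange (retention) gives 13, addition to boron gives complex 14, iodonium formation triggers the stereospecific 1,2-shift of C2 from boron to C1, and anti elimination of boron and iodide from 15 inverts the alkene geometry, so the (E)-alkenyl metal becomes the (Z)-trisubstituted C1=C10 alkene while C3 is untouched.

**Step 7**
Reactants: 16 (4S,2E,6Z)-4,12-bis(tert-butyldimethylsilyloxy)-1,1-dimethoxy-3,7-dimethyldodeca-2,6-dien-10-yne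
Product: 17 (4S,2E,6Z)-4,12-bis(tert-butyldimethylsilyloxy)-3,7-dimethyldodeca-2,6-dien-10-ynal
Conditions: oxalic acid, wet SiO2, CH2Cl2, rt
Reagents that add atoms: water, O
Why: Acid-catalysed hydrolysis of the allylic dimethyl acetal, which is far more labile than the two silyl ethers, releases the (E)-enal without touching C3 or either alkene.

**Step 8**
Reactants: 17 (4S,2E,6Z)-4,12-bis(tert-butyldimethylsilyloxy)-3,7-dimethyldodeca-2,6-dien-10-ynal
Product: 18 (3S,6R,1(10)Z,4E)-3,13-bis(tert-butyldimethylsilyloxy)germacra-1(10),4,7(11)-trien-12,6-olide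
Conditions: Ni(cod)2 (20 mol %), chiral C2-symmetric imidazolinium tetrafluoroborate (24 mol %), KOtBu (24 mol %), PhOCHO (2 equiv), Et3N (0.5 equiv), toluene, 60 °C, 17 added over 12 h (final 1 mM)
Reagents that add atoms: phenyl formate (CO source), O=COc1ccccc1
Why: Proposed new method: zerovalent nickel bearing a chiral N-heterocyclic carbene joins aldehyde carbon C6 to the tether-bearing alkyne carbon C7 by oxidative cyclization to a ring-fused oxanickelacyclopentene (the elementary step of nickel-catalysed reductive macrocyclization of ynals), the Ni–C11 bond then inserts CO released slowly from phenyl formate and C–O reductive elimination closes the butenolide (C11–C12 and O–C12) and regenerates the catalyst, the new C6 centre (R) being fixed in the oxidative cyclization by the ligand matched to the C3 silyloxy centre; the closest known reaction types are the hetero-Pauson–Khand cyclocarbonylation of short-tether ynals to fused butenolides and the nickel-catalysed [2+2+1] carbonylative cycloaddition of imines and alkynes with phenyl formate as CO source.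

**Step 9**
Reactants: 18 (3S,6R,1(10)Z,4E)-3,13-bis(tert-butyldimethylsilyloxy)germacra-1(10),4,7(11)-trien-12,6-olide
Product: 19 (3S,6R,1(10)Z,4E)-3,13-dihydroxygermacra-1(10),4,7(11)-trien-12,6-olide
Conditions: HF·pyridine, pyridine, THF, 0 °C to rt
Reagents that add atoms: none
Why: Fluoride-mediated desilylation of both silyl ethers under pyridine-buffered, non-basic conditions that leave the base-sensitive butenolide and both stereocentres untouched.

**Step 10**
Reactants: 19 (3S,6R,1(10)Z,4E)-3,13-dihydroxygermacra-1(10),4,7(11)-trien-12,6-olide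
Product: 20 (3S,6R,1(10)Z,4E)-13-acetoxy-3-hydroxygermacra-1(10),4,7(11)-trien-12,6-olide
Conditions: Ac2O (1.1 equiv), 2,4,6-collidine, CH2Cl2, −40 °C to 0 °C
Reagents that add atoms: acetic anhydride, CC(=O)OC(C)=O
Why: Selective acylation, because the unhindered primary allylic C13 hydroxyl reacts much faster than the hindered secondary C3 hydroxyl at low temperature with a weak base.

**Step 11**
Reactants: 20 (3S,6R,1(10)Z,4E)-13-acetoxy-3-hydroxygermacra-1(10),4,7(11)-trien-12,6-olide; 21 (E)-2-methylbut-2-enoyl chloride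
Product: 22 (3S,6R,1(10)Z,4E)-13-acetoxy-3-[(E)-2-methylbut-2-enoyloxy]germacra-1(10),4,7(11)-trien-12,6-olide (CNP0198881.1)
Conditions: pyridine, DMAP (cat.), CH2Cl2, 0 °C to rt
Reagents that add atoms: none
Why: DMAP-catalysed acylation of the remaining secondary alcohol with retention at C3, pyridine being used instead of a trialkylamine so that no vinylketene forms and the (E)-geometry of the tiglate is kept.

**Compound list**
1 | propanal | CCC=O | starting material
2 | 2,2-dimethoxyacetaldehyde | COC(OC)C=O | starting material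
3 | 3-hydroxy-4,4-dimethoxy-2-methylbutanal (aldol adduct, diastereomer mixture) | COC(OC)C(O)C(C)C=O | intermediate
4 | (E)-4,4-dimethoxy-2-methylbut-2-enal | O=C/C(C)=C/C(OC)OC | intermediate
5 | (2S,3E)-5,5-dimethoxy-3-methyl-1-(4,4,5,5-tetramethyl-1,3,2-dioxaborolan-2-yl)pent-3-en-2-ol | O[C@H](/C(C)=C/C(OC)OC)CB1OC(C)(C)C(C)(C)O1 | intermediate
6 | tert-butyl{[(2S,3E)-5,5-dimethoxy-3-methyl-1-(4,4,5,5-tetramethyl-1,3,2-dioxaborolan-2-yl)pent-3-en-2-yl]oxy}dimethylsilane | CC(C)(C)[Si](C)(C)O[C@H](/C(C)=C/C(OC)OC)CB1OC(C)(C)C(C)(C)O1 | intermediate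
7 | hexa-1,5-diyne | C#CCCC#C | starting material
8 | lithium hexa-1,5-diyn-1-ide | [Li]C#CCCC#C | intermediate
9 | lithium hepta-2,6-diyn-1-olate | [Li+].[O-]CC#CCCC#C | intermediate
10 | tert-butyl(hepta-2,6-diyn-1-yloxy)dimethylsilane | C#CCCC#CCO[Si](C)(C)C(C)(C)C | intermediate
11 | (E)-{7-[(tert-butyldimethylsilyl)oxy]-2-methylhept-1-en-5-yn-1-yl}dimethylalumane (Al cis to methyl) | C[Al](C)/C=C(\C)CCC#CCO[Si](C)(C)C(C)(C)C | intermediate
12 | (E)-tert-butyl[(7-iodo-6-methylhept-6-en-2-yn-1-yl)oxy]dimethylsilane (I cis to methyl) | I/C=C(\C)CCC#CCO[Si](C)(C)C(C)(C)C | intermediate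
13 | (E)-{7-[(tert-butyldimethylsilyl)oxy]-2-methylhept-1-en-5-yn-1-yl}lithium | [Li]/C=C(\C)CCC#CCO[Si](C)(C)C(C)(C)C | intermediate
14 | lithium pinacolato borate carrying the (2S,3E)-2-silyloxy-5,5-dimethoxy-3-methylpent-3-en-1-yl group of 6 and the (E)-alkenyl group of 13 on boron | [Li+].CC(C)(C)[Si](C)(C)O[C@H](/C(C)=C/C(OC)OC)C[B-]1(/C=C(\C)CCC#CCO[Si](C)(C)C(C)(C)C)OC(C)(C)C(C)(C)O1 | intermediate
15 | (4S,2E)-4,12-bis(tert-butyldimethylsilyloxy)-7-iodo-1,1-dimethoxy-3,7-dimethyl-6-(4,4,5,5-tetramethyl-1,3,2-dioxaborolan-2-yl)dodec-2-en-10-yne (anti adduct; one of the two C6/C7 anti diastereomers drawn, both give 16) | CC(C)(C)[Si](C)(C)O[C@H](/C(C)=C/C(OC)OC)C[C@H](B1OC(C)(C)C(C)(C)O1)[C@@](C)(I)CCC#CCO[Si](C)(C)C(C)(C)C | intermediate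
16 | (4S,2E,6Z)-4,12-bis(tert-butyldimethylsilyloxy)-1,1-dimethoxy-3,7-dimethyldodeca-2,6-dien-10-yne | CC(C)(C)[Si](C)(C)O[C@H](/C(C)=C/C(OC)OC)C/C=C(/C)CCC#CCO[Si](C)(C)C(C)(C)C | intermediate
17 | (4S,2E,6Z)-4,12-bis(tert-butyldimethylsilyloxy)-3,7-dimethyldodeca-2,6-dien-10-ynal | CC(C)(C)[Si](C)(C)O[C@H](/C(C)=C/C=O)C/C=C(/C)CCC#CCO[Si](C)(C)C(C)(C)C | intermediate
18 | (3S,6R,1(10)Z,4E)-3,13-bis(tert-butyldimethylsilyloxy)germacra-1(10),4,7(11)-trien-12,6-olide | CC(C)(C)[Si](C)(C)O[C@H]1C/C=C(/C)CCC2=C(CO[Si](C)(C)C(C)(C)C)C(=O)O[C@@H]2/C=C/1C | intermediate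
19 | (3S,6R,1(10)Z,4E)-3,13-dihydroxygermacra-1(10),4,7(11)-trien-12,6-olide | O[C@H]1C/C=C(/C)CCC2=C(CO)C(=O)O[C@@H]2/C=C/1C | intermediate
20 | (3S,6R,1(10)Z,4E)-13-acetoxy-3-hydroxygermacra-1(10),4,7(11)-trien-12,6-olide | O[C@H]1C/C=C(/C)CCC2=C(COC(C)=O)C(=O)O[C@@H]2/C=C/1C | intermediate
21 | (E)-2-methylbut-2-enoyl chloride (tigloyl chloride) | C/C=C(\C)C(Cl)=O | starting material
22 | (3S,6R,1(10)Z,4E)-13-acetoxy-3-[(E)-2-methylbut-2-enoyloxy]germacra-1(10),4,7(11)-trien-12,6-olide (CNP0198881.1) | C/C=C(\C)C(=O)O[C@H]1C/C=C(/C)CCC2=C(COC(C)=O)C(=O)O[C@@H]2/C=C/1C | target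

**Step count and risks**
Total steps: 11. Longest linear sequence: 9 steps (steps 1–3 and 6–11); steps 4–5 are the second branch, joined at step 6.

Most likely to fail:

Step 8 (the proposed new step). Possible failures are oligomerisation instead of ten-membered ring closure, endo-mode coupling at C11, nickel carbonyl formation that stops the catalyst, or poor control at C6. The fallback uses known chemistry, sets out from 6 and 7 and comes back at 18. Hexadiyne 7 is mono-silylated (n-BuLi, Me3SiCl) to trimethyl(hexa-1,5-diyn-1-yl)silane F1. F1 is carboaluminated and iodinated as in step 5 to (E)-(6-iodo-5-methylhex-5-en-1-yn-1-yl)trimethylsilane F2, which is joined to 6 by the Zweifel protocol of step 6 to give the silyl alkyne F3. K2CO3 in MeOH frees the terminal alkyne F4, and LiN(SiMe3)2 followed by ClCO2Me gives the ynoate F5. A MgI2-promoted β-iodo aldol reaction (Morita–Baylis–Hillman type) with paraformaldehyde gives the (Z)-β-iodo-α-(hydroxymethyl)acrylate F6 with iodine cis to the ester, which is silylated (TBSCl, imidazole) to F7. Acetal hydrolysis as in step 7 gives the iodo aldehyde F8. An intramolecular Nozaki–Hiyama–Kishi reaction (CrCl2, NiCl2 cat., DMSO/THF, high dilution) then forms C6–C7, and the chromium alkoxide lactonises onto the cis ester to give 18; the C6 epimers are separated by chromatography.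

Step 6. The β-silyloxy boronate complex 14 may lose boron and silyloxide (β-elimination), or iodine may attack elsewhere. The fallback makes the same C1–C2 bond with retention by Suzuki–Miyaura coupling; it sets out from 6 and comes back at 16. tert-Butyldimethyl(prop-2-yn-1-yloxy)silane is lithiated and opens ethylene oxide (BF3·OEt2) to give 5-(tert-butyldimethylsilyloxy)pent-3-yn-1-ol F9, and CBr4/PPh3 gives the bromide F10. Its Grignard reagent, transmetalated to copper (CuBr·SMe2), adds syn across propyne (Normant carbocupration), and iodinolysis gives the (Z)-iodide F11 with iodine cis to the chain. Pd(OAc)2/SPhos, K3PO4, toluene/H2O, 80 °C couples F11 with the primary boronic ester 6 to give 16.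

Step 2. Possible failures are low enantioselectivity on this α-branched enal, conjugate addition, or loss of boron from the β-oxido boronate. The fallback sets the centre by reduction and installs boron afterwards; it sets out from 4 and comes back at 6. Chloromethyllithium (ICH2Cl, MeLi·LiBr, −78 °C) adds to 4 to give the racemic chlorohydrin F12, and Dess–Martin periodinane gives the chloromethyl enone F13. Corey–Bakshi–Shibata reduction (oxazaborolidine enantiomer chosen for the 2R alcohol, BH3·SMe2) gives (2R,3E)-chlorohydrin F14, which has the same spatial arrangement as 5. TBSCl/imidazole gives F15, and copper-catalysed borylation of the primary chloride (CuI, PPh3, LiOMe, B2pin2, Bu4NI, DMF) gives 6.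

**Further compounds**
F1 | step 8 | trimethyl(hexa-1,5-diyn-1-yl)silane | C#CCCC#C[Si](C)(C)C
F2 | step 8 | (E)-(6-iodo-5-methylhex-5-en-1-yn-1-yl)trimethylsilane | I/C=C(\C)CCC#C[Si](C)(C)C
F3 | step 8 | (4S,2E,6Z)-4-(tert-butyldimethylsilyloxy)-1,1-dimethoxy-3,7-dimethyl-11-(trimethylsilyl)undeca-2,6-dien-10-yne | CC(C)(C)[Si](C)(C)O[C@H](/C(C)=C/C(OC)OC)C/C=C(/C)CCC#C[Si](C)(C)C
F4 | step 8 | (4S,2E,6Z)-4-(tert-butyldimethylsilyloxy)-1,1-dimethoxy-3,7-dimethylundeca-2,6-dien-10-yne | CC(C)(C)[Si](C)(C)O[C@H](/C(C)=C/C(OC)OC)C/C=C(/C)CCC#C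
F5 | step 8 | methyl (9S,6Z,10E)-9-(tert-butyldimethylsilyloxy)-12,12-dimethoxy-6,10-dimethyldodeca-6,10-dien-2-ynoate | CC(C)(C)[Si](C)(C)O[C@H](/C(C)=C/C(OC)OC)C/C=C(/C)CCC#CC(=O)OC
F6 | step 8 | methyl (9S,2Z,6Z,10E)-9-(tert-butyldimethylsilyloxy)-2-(hydroxymethyl)-3-iodo-12,12-dimethoxy-6,10-dimethyldodeca-2,6,10-trienoate | CC(C)(C)[Si](C)(C)O[C@H](/C(C)=C/C(OC)OC)C/C=C(/C)CC/C(I)=C(\CO)C(=O)OC
F7 | step 8 | methyl (9S,2Z,6Z,10E)-9-(tert-butyldimethylsilyloxy)-2-[(tert-butyldimethylsilyloxy)methyl]-3-iodo-12,12-dimethoxy-6,10-dimethyldodeca-2,6,10-trienoate | CC(C)(C)[Si](C)(C)O[C@H](/C(C)=C/C(OC)OC)C/C=C(/C)CC/C(I)=C(\CO[Si](C)(C)C(C)(C)C)C(=O)OC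
F8 | step 8 | methyl (9S,2Z,6Z,10E)-9-(tert-butyldimethylsilyloxy)-2-[(tert-butyldimethylsilyloxy)methyl]-3-iodo-6,10-dimethyl-12-oxododeca-2,6,10-trienoate | CC(C)(C)[Si](C)(C)O[C@H](/C(C)=C/C=O)C/C=C(/C)CC/C(I)=C(\CO[Si](C)(C)C(C)(C)C)C(=O)OC
F9 | step 6 | 5-(tert-butyldimethylsilyloxy)pent-3-yn-1-ol | OCCC#CCO[Si](C)(C)C(C)(C)C
F10 | step 6 | [(5-bromopent-2-yn-1-yl)oxy](tert-butyl)dimethylsilane | BrCCC#CCO[Si](C)(C)C(C)(C)C
F11 | step 6 | (Z)-tert-butyl[(7-iodo-6-methylhept-6-en-2-yn-1-yl)oxy]dimethylsilane | I/C=C(/C)CCC#CCO[Si](C)(C)C(C)(C)C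
F12 | step 2 | (E)-1-chloro-5,5-dimethoxy-3-methylpent-3-en-2-ol (racemic) | OC(/C(C)=C/C(OC)OC)CCl
F13 | step 2 | (E)-1-chloro-5,5-dimethoxy-3-methylpent-3-en-2-one | O=C(/C(C)=C/C(OC)OC)CCl
F14 | step 2 | (2R,3E)-1-chloro-5,5-dimethoxy-3-methylpent-3-en-2-ol | O[C@H](/C(C)=C/C(OC)OC)CCl
F15 | step 2 | tert-butyl{[(2R,3E)-1-chloro-5,5-dimethoxy-3-methylpent-3-en-2-yl]oxy}dimethylsilane | CC(C)(C)[Si](C)(C)O[C@H](/C(C)=C/C(OC)OC)CCl
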